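(The runs were generated by integration from invented constants, and the scatter is random.)

**One-step world.** In a one-step world each turn of the catalyst takes one partner and one substrate and gives one product, so I counted turnovers, and I expected the count to end with the partner, the limiting reagent, since 0.0416 M stood against 0.104 M of the two substrates together.

| flask | left-handed substrate | right-handed substrate | partner | catalyst | remark | time |
|---|---|---|---|---|---|---|
| south-west | 0.052 M | 0.052 M | 0.028 M | 6.2 mM | run made earlier |  |
| west | 0.052 M | 0.052 M | 0.062 M | 6.2 mM | run made earlier |  |
| flask | 0.052 M | 0.052 M | 0.0416 M | 6.2 mM |  | 5.0 h |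

| run | time / h | left-handed product / % | right-handed product / % |
|---|---|---|---|
| south-west | 0.833 | 13.5 | 7.1 |
| south-west | 1.50 | 13.1 | 8.3 |
| south-west | 2.50 | 15.0 | 11.4 |
| south-west | 3.00 | 13.6 | 10.7 |
| south-west | 4.00 | 14.8 | 10.9 |
| south-west | 5.00 | 13.5 | 10.8 |
| south-west | 6.00 | 13.6 | 11.1 |
| west | 0.833 | 22.5 | 16.1 |
| west | 1.50 | 28.6 | 18.9 |
| west | 2.50 | 30.3 | 21.0 |
| west | 3.00 | 26.9 | 23.4 |
| west | 4.00 | 27.6 | 24.0 |
| west | 5.00 | 27.1 | 24.5 |
| west | 6.00 | 26.4 | 26.6 |

(readings scatter by 1 percentage point)

- catalyst is single-handed; left-handed substrate and right-handed substrate are mirror images of each other, charged as a racemate, each of them at the stated concentration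
- the earlier runs were read with a standard deviation of 1 percentage point
- an excess is below zero if the other one leads

1. excess of left-handed product over right-handed product in the product at 6.0 min
2. excess of left-handed product over right-handed product in the product at 5.0 h
3. part of the left-handed substrate and right-handed substrate charged together that has reacted at 5.0 h

**First rung.** The turnovers came first: by 0.833 h the south-west run held 83.4% of the product read at 6.00 h, and the west run held 72.8% of its own. The early time asked for lies on this rung.

**Second rung.** Handedness moved later: in the south-west run the excess read 31.1% at 0.833 h and 10.1% at 6.00 h, while from 2.50 h on the total stayed level within the scatter. The excess asked for at 5.0 h lies on this rung.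

**The count.** The last readings showed product for 91.7% of the partner charged in the south-west run and 88.9% in the west run, and I carried their mean, 90.3%. For this flask that share, times partner over catalyst, gave 6.06 delivered turnovers, meaning products made per catalyst, out of 6.71 allowed. I therefore expected 36.1% reacted.

**The forecast.** The forecast gave a product excess of 40% at 6.0 min and of 9% at 5.0 h, and 36.5% reacted at 5.0 h, a conversion slightly above mine, on the ground that “Both earlier runs plateau at about 90% of their cap”.

**The result.** The flask gave a product excess of 35.8% at 6.0 min and of 5.27% at 5.0 h, and 36.2% reacted at 5.0 h.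

    partner + catalyst + left-handed substrate → catalyst + left-handed product (k = 1.24 M⁻² s⁻¹)
    partner + catalyst + right-handed substrate → catalyst + right-handed product (k = 0.560 M⁻² s⁻¹)
    left-handed product ⇌ right-handed product (k = 5.49 × 10⁻⁵ s⁻¹)
    partner → decomposed reagent (k = 2.78 × 10⁻⁵ s⁻¹)
    partner ⇌ dormant form (K = 3.74, k = 2.16 × 10⁻⁵ s⁻¹)

At 5.00 h the flask kept 0.11% of its partner against 53% of its left-handed substrate, while the decomposed reagent and dormant form together held 9.50% of the partner charge. Counted as turnovers, the flask delivered 6.06, beside my 6.06.

**Second flask.** With 0.071 M of partner and the recipe otherwise unchanged, the same share gave an estimate of 10.3 delivered turnovers, which is 61.7% reacted at 5.0 h. The computed flask gave 59.8%, which is 10.0 turnovers.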